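**Assumption:** 5,7-dihydroxychromone, 3-chloro-3-methylbut-1-yne and (S)-MeO-F12-BIPHEP are treated as catalogue items. The target's single stereocentre is (2S), the natural flavanone configuration.

## Retrosynthetic overview
1. Target 11 ⇐ tris-MOM ether 10 by one mild global acid deprotection (no hydrogenolysis or BBr3, so the chromene C=C survives).
2. C2–aryl bond and the only stereocentre ⇐ Rh/(S)-biaryl-bisphosphine asymmetric 1,4-addition of chromenylboronic acid 7 to 5,7-bis(MOM)chromone 9.
3. 7 ⇐ bromide 6 ⇐ OMe→OMOM swap on 6-bromo-8-methoxy-2,2-dimethylchromene 4.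
4. 4 ⇐ propargyl Claisen/6π-electrocyclization of aryl 1,1-dimethylpropargyl ether 3 ⇐ 4-bromo-2-methoxyphenol 1.
5. Ring order: chromone A/C rings purchased; B-ring 2H-pyran formed in step 2; C2 stereocentre set in step 7.

## Route

**Step 1**
Reactants: 1, 4-bromo-2-methoxyphenol; 2, 3-chloro-3-methylbut-1-yne
Product: 3, 4-bromo-2-methoxy-1-[(2-methylbut-3-yn-2-yl)oxy]benzene
Conditions: 2 (1.3 equiv), DBU, CuCl2·2H2O (cat.), MeCN, 0 °C → rt
Reagents that add atoms: none beyond reactant 2 (C#CC(C)(C)Cl)
Why: Cu-catalysed propargylic O-alkylation of the only free phenol gives the tertiary aryl propargyl ether, with oxygen para to Br as the target requires.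

**Step 2**
Reactants: 3
Product: 4, 6-bromo-8-methoxy-2,2-dimethyl-2H-chromene
Conditions: PhNEt2, 190 °C, 3 h
Reagents that add atoms: none
Why: Aromatic propargyl Claisen rearrangement, then 1,5-H shift and 6π-oxa-electrocyclization, closes the pyran onto the only free ortho carbon (the other is blocked by OMe).

**Step 3**
Reactants: 4
Product: 5, 6-bromo-2,2-dimethyl-2H-chromen-8-ol
Conditions: EtSNa (3 equiv), DMF, 120 °C; cold dilute HCl work-up
Reagents that add atoms: none
Why: SN2 O-demethylation by thiolate is non-acidic, so the chromene olefin survives, and unactivated electron-rich aryl bromides tolerate these conditions.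

**Step 4**
Reactants: 5
Product: 6, 6-bromo-8-(methoxymethoxy)-2,2-dimethyl-2H-chromene
Conditions: MOMCl, i-Pr2NEt, CH2Cl2, 0 °C → rt
Reagents that add atoms: chloromethyl methyl ether, COCCl
Why: Standard phenol MOM protection installs a group that is stable to BuLi and neutral Rh conditions and removable by mild acid.

**Step 5**
Reactants: 6
Product: 7, [8-(methoxymethoxy)-2,2-dimethyl-2H-chromen-6-yl]boronic acid
Conditions: n-BuLi, THF, −78 °C; B(Oi-Pr)3, −78 °C → rt; sat. aq NH4Cl
Reagents that add atoms: triisopropyl borate, CC(C)OB(OC(C)C)OC(C)C; water, O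
Why: Br–Li exchange at −78 °C is faster than ortho-lithiation or addition to the olefin, and borate trapping with near-neutral hydrolysis gives the boronic acid with MOM intact.

**Step 6**
Reactants: 8, 5,7-dihydroxy-4H-chromen-4-one
Product: 9, 5,7-bis(methoxymethoxy)-4H-chromen-4-one
Conditions: NaH (2.4 equiv), MOMCl (2.6 equiv), DMF, 0 °C → rt
Reagents that add atoms: chloromethyl methyl ether, COCCl
Why: Williamson-type O-alkylation; NaH is needed to alkylate the chelated 5-OH as well as the acidic 7-OH, and protecting both removes acidic protons from the coupling step.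

**Step 7**
Reactants: 9; 7 (2.5 equiv)
Product: 10, (2S)-5,7-bis(methoxymethoxy)-2-[8-(methoxymethoxy)-2,2-dimethyl-2H-chromen-6-yl]-2,3-dihydro-4H-chromen-4-one
Conditions: [Rh(OH)(cod)]2 (2.5 mol %), (S)-MeO-F12-BIPHEP (5.5 mol %), CH2Cl2/H2O (10:1), 30 °C
Reagents that add atoms: none (water supplies only H at C3)
Why: Hayashi–Miyaura asymmetric 1,4-addition; by analogy with (S)-BINAP-type ligands giving (S)-3-arylcyclohexanones and (R)-ligands giving (R)-4-arylchromanones, the (S)-ligand should deliver the aryl to the enone face that gives 2S, and the base-free, low-temperature conditions suppress retro-oxa-Michael opening.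

**Step 8**
Reactants: 10
Product: 11, (2S)-5,7-dihydroxy-2-(8-hydroxy-2,2-dimethyl-2H-chromen-6-yl)-2,3-dihydro-4H-chromen-4-one (target)
Conditions: 3 M aq HCl/MeOH (1:4), 45 °C, ~3 h; confirm ee by chiral HPLC
Reagents that add atoms: none
Why: Acid-catalysed acetal solvolysis removes all three MOM groups; under mild acid the chromene olefin is inert and C2 is not epimerised, since racemisation needs base-mediated ring opening.

## Compound list
1 | 4-bromo-2-methoxyphenol | COc1cc(Br)ccc1O | starting material
2 | 3-chloro-3-methylbut-1-yne | C#CC(C)(C)Cl | starting material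
3 | 4-bromo-2-methoxy-1-[(2-methylbut-3-yn-2-yl)oxy]benzene | COc1cc(Br)ccc1OC(C)(C)C#C | intermediate
4 | 6-bromo-8-methoxy-2,2-dimethyl-2H-chromene | COc1cc(Br)cc2C=CC(C)(C)Oc12 | intermediate
5 | 6-bromo-2,2-dimethyl-2H-chromen-8-ol | Oc1cc(Br)cc2C=CC(C)(C)Oc12 | intermediate
6 | 6-bromo-8-(methoxymethoxy)-2,2-dimethyl-2H-chromene | COCOc1cc(Br)cc2C=CC(C)(C)Oc12 | intermediate
7 | [8-(methoxymethoxy)-2,2-dimethyl-2H-chromen-6-yl]boronic acid | COCOc1cc(B(O)O)cc2C=CC(C)(C)Oc12 | intermediate
8 | 5,7-dihydroxy-4H-chromen-4-one | O=c1ccoc2cc(O)cc(O)c12 | starting material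
9 | 5,7-bis(methoxymethoxy)-4H-chromen-4-one | COCOc1cc(OCOC)c2c(c1)occc2=O | intermediate
10 | (2S)-5,7-bis(methoxymethoxy)-2-[8-(methoxymethoxy)-2,2-dimethyl-2H-chromen-6-yl]chroman-4-one | CC1(C)C=Cc2cc([C@@H]3CC(=O)c4c(OCOC)cc(OCOC)cc4O3)cc(OCOC)c2O1 | intermediate
11 | (2S)-5,7-dihydroxy-2-(8-hydroxy-2,2-dimethyl-2H-chromen-6-yl)chroman-4-one | CC1(C)C=Cc2cc([C@@H]3CC(=O)c4c(O)cc(O)cc4O3)cc(O)c2O1 | target

## Summary
Total steps: 8 (convergent).
Longest linear sequence: 7 (steps 1–5, 7, 8).

Steps most likely to fail:
1. **Step 7** (electron-rich chromone is a weak acceptor; protodeboronation of 7; the absolute sense rests on analogy and must be confirmed by CD or rotation). Fallback: abandon the 1,4-addition. Quench the aryllithium from 6 with DMF to give the aldehyde, condense it with a tert-butyl 3-[2-hydroxy-4,6-bis(methoxymethoxy)phenyl]-3-oxopropanoate, close the ring by a cinchona–thiourea-catalysed enantioselective oxa-Michael reaction, then decarboxylate.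
2. **Step 8** (acid could partly racemise C2 or damage the chromene). Fallback: change the protecting-group plan to TBS ethers on 7-OH and the chromene 8-OH with the chelated 5-OH left free, and finish with HF·pyridine or AcOH-buffered fluoride instead of acid.
3. **Step 3** (thiolate demethylation at 120 °C next to an aryl bromide and chromene). Fallback: install the phenol oxidatively instead. O-propargylate 5-bromosalicylaldehyde with 2, convert CHO to OH by Baeyer–Villiger oxidation (mCPBA) and formate methanolysis, MOM-protect, then run the Claisen cyclization to reach 6 directly.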